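# Proposed synthesis of CNP0156298.2 by asymmetric intramolecular Buchner ring expansion of a thymol-derived diazoketone

## Numbering used throughout

Guaiane numbering is used for the bicyclic core: five-membered ring C1–C5, seven-membered ring C1, C5–C10, C11 the isopropyl methine on C7, C14 the methyl on C10, C15 the methyl on C4.

Compounds:
- 1 thymol
- 2 thymol methyl ether
- 3 aryl chloro(methoxy)methane (not isolated)
- 4 aryl aldehyde
- 5 malonic acid
- 6 benzylidenemalonic acid (not isolated)
- 7 cinnamic acid
- 8 arylpropanoic acid
- 9 acid chloride (not isolated)
- 10 diazoketone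
- 11 norcaradiene (not isolated)
- 12 azulenone
- 13 C4 tertiary alcohol with the C8 trienol ether
- 14 dienone
- 15 allylic alcohol
- 16 saturated diol
- 17 vanillic acid
- 18 bis-silyl vanillate (not isolated)
- 19 O-silyl vanillic acid
- 20 C8 ester with the C4 tertiary alcohol
- 21 C4 sulfamate salt (not isolated)
- 22 silyl-protected target
- 23 target

## Analysis of the target

Compound 23 is the vanillate (4-hydroxy-3-methoxybenzoate) of a guaiane alcohol, a hydroazulene in which a five-membered ring (C1–C5) and a seven-membered ring (C1, C5–C10) share the C1–C5 bond. The five-membered ring holds a trisubstituted C3=C4 double bond with a methyl group on C4. The seven-membered ring holds the tetrasubstituted ring-fusion double bond C1=C10 with a methyl group on C10, an isopropyl group on C7 and the ester oxygen on C8. There are three stereocenters, C5 (R), C7 (R) and C8 (S). C7 and C8 are neighbours with isopropyl trans to oxygen, whereas C5 is separated from them by the C6 methylene (H5 cis to H8, trans to H7), so it cannot be set from C7/C8 by a neighbouring-group effect. The two double bonds form a skipped diene in which C2 and the stereogenic C5 are doubly allylic, so acid, base or radicals can move the double bonds into conjugation or epimerise C5; the aryl ester and the free phenol restrict late reagents further. The difficulty is therefore to build a seven-membered ring with a tetrasubstituted ring-fusion alkene, to set C5 independently of C7/C8, and to introduce C3=C4 regioselectively when little else is tolerated. The strategy rests on the substitution pattern of the seven-membered ring: C10 (methyl), C9, C8 (oxygen), C7 (isopropyl), C6 and C1 map onto the methyl-, hydroxyl- and isopropyl-bearing ring of thymol 1, with C1 being the carbon para to oxygen. Only C5 has to be inserted between C1 and C6, and if it is delivered from a C2–C3–C4 tether on C1 the same event closes the five-membered ring.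

## Retrosynthetic reasoning

**23 to 22.** The phenol is unmasked last. No skeletal bond is cut; 22 carries the phenol as a silyl ether so that the final operation can be run buffered and non-hydrolytic, which the skipped diene and the ester require.

**22 to 20 (through 21).** The C3=C4 double bond is traced back to a C4 tertiary carbinol. The alkene cannot be present earlier because it would not survive the hydrogenation of C6=C7, whereas a tertiary alcohol is an inert spectator. The forward reaction must be a syn elimination: in 20 the hydroxyl is trans to H5, so a syn process cannot reach C5 and cannot form the conjugated C4=C5 isomer.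

**20 to 16 and 19.** The ester C–O bond is cut, which makes the route convergent and keeps the aromatic acid out of all earlier steps. The forward acylation only has to distinguish a secondary from a tertiary hydroxyl. Acid 19 comes from vanillic acid 17 through 18.

**16 to 15.** The two C–H bonds at C6 and C7 are removed. Keeping C6=C7 until after C8 is set lets the C8 hydroxyl relay its configuration to C7 by a directed hydrogenation, which gives exactly the trans relation of isopropyl and oxygen.

**15 to 14.** The C8–H bond is cut back to the ketone. A catalyst-controlled reduction sets C8 without reference to the remote C5.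

**14 to 13.** The C8 carbonyl is the hydrolysed form of a methyl enol ether, that is, the oxygen of 1 carried through the whole route. The forward step must protonate C9 and nothing else, so that C1=C10 stays where the arene left it.

**13 to 12.** The C4–C15 bond is cut. The C4 ketone of 12 is flanked by H5, which is doubly allylic and alpha to the carbonyl, so the ketone is consumed immediately by a non-basic methyl nucleophile.

**12 to 10 (through 11).** This is the key disconnection: C1–C5 and C5–C6 are cut and C5 becomes the diazo carbon of 10. It is chosen because it is the only cut that returns an intact benzene ring already carrying C14, the isopropyl group and the oxygen in the right order. The forward reaction forms two rings, two skeletal bonds, the C5 stereocenter and the tetrasubstituted C1=C10 bond in one operation. It must add the carbene across C1–C6 rather than across the methyl-bearing side, and with enantioface control.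

**10 to 1 and 5.** The tether is dismantled at C4–C5 (acylation of a diazomethane equivalent by 9, made from 8), then at C2–C3 (aldehyde 4 condensed with malonic acid 5 to 7 through 6, then saturation to 8), then at C1–C2 (formylation of 2 para to oxygen through 3). Ether 2 is the O-methyl derivative of 1.

## Alternatives that were turned down

**Alternative 1:** ring closure at C7–C8 by intramolecular allylation.
- Disconnection: the C7–C8 bond is cut to the bromo aldehyde A1, a cyclopentene that already has C3=C4 and C5, an aldehyde arm on C1 (C8, through a ketal-protected C10) and a 2-methylallyl bromide arm on C5.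
- Forward key step: a divalent chromium salt turns the allylic bromide into an allylchromium species that adds to the aldehyde through its gamma carbon C7. This closes the seven-membered ring and gives the hydroazulenol A2 with a C7 isopropenyl group anti to the C8 hydroxyl.
- For: C7 and C8 are created together with the correct relative configuration by a cyclic transition state, and C3=C4 and C5 are in place from the start. In these two respects it is stronger than the chosen route, which needs a late dehydration and a separate hydrogenation.
- Against: A1 needs two ring stereocenters (C1 and C5), one of which is later destroyed. The relation of C7/C8 to C5 depends on the conformation of a forming seven-membered ring. After the key step the isopropenyl group must be saturated beside C3=C4, and the C10 ketal must be turned into the methyl-bearing tetrasubstituted C1=C10 alkene. That requires enolisation of a C10 carbonyl toward C1, while enolisation toward C9 would expel the C8 oxygen by beta-elimination.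
- Comparison: the chosen strategy obtains all seven ring carbons, C14, the isopropyl group, the oxygen and the C1=C10 alkene from 1, and forms both rings in one step from a precursor about six steps away. That brevity and the free alkene placement are what it offers in place of the built-in C7/C8 control.

**Alternative 2:** both rings by an allenic carbonylative [2+2+1] cycloaddition, then reductive transposition.
- Disconnection: the bicycle is cut to the acyclic allenyne A3, which carries the C7/C8 stereodiad, a methyl alkyne (C4, C5) and a 1,1-disubstituted allene (C10, C1, C2).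
- Forward key step: a monovalent rhodium carbonyl catalyst under carbonylative conditions joins C5 to C1 and inserts a carbonyl as C3 between C2 and C4. The product is the dienone A4 with C1=C10 and both methyl groups in place. The C3 carbonyl would then be reduced and the derived allylic diazene would shift the alkene to C3=C4 while delivering hydrogen to C5.
- For: both rings are made in one step, as in the chosen route. C7 and C8 are set in an open chain by dependable acyclic methods before cyclisation and are never at risk afterwards, which is stronger than setting them late on a sensitive ring. No acid-labile cycloheptatriene is involved.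
- Against: A3 must be assembled linearly. The C3 oxygen is an extra atom that has to be removed. C5 is set only indirectly, through the configuration of a C3 carbinol remote from all other stereocenters, and that takes about three further operations.
- Comparison: the chosen strategy sets C5 in the ring-forming event itself and starts from a commodity aromatic, so it is shorter. It pays with later and less secure control of C7 and C8.

**Alternative 3:** seven-membered ring by Claisen ring expansion of a chiral-pool lactone.
- Disconnection: the C5–C6 bond is cut by a retro-Claisen step to the 2-methylenetetrahydrofuran A6, made by methylenation of the lactone A5. C8 comes from the chiral pool, and C10 is a quaternary carbon bearing methyl, the ring oxygen and a ketal-protected cyclopentenyl group.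
- Forward key step: heating A6 bonds the exocyclic enol ether carbon C6 to C5 of the cyclopentene and breaks O–C10. This gives the cycloheptenone A7 with a C7 ketone, the C1=C10 alkene and C5–H.
- For: the absolute configuration at C8 is secure from the start. The tetrasubstituted alkene is placed regiospecifically by the sigmatropic shift. C5 arises by chirality transfer through an ordered transition state, which is as good as or better than the catalyst control of the chosen route.
- Against: C5 is only as pure as the quaternary C10 of A5, which must be set relative to C8 by addition to a ketone. The five-to-seven ring expansion needs a strained boat-like transition state and heat on an acid-sensitive enol ether. The carbonyl of A7 sits at C7, so the isopropyl group must still be introduced by C–C bond formation, the oxygen removed and C7 set. The C4 ketal still has to become the C3=C4 methyl alkene, the same late problem as in the chosen route.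
- Comparison: the chosen strategy has the isopropyl group and the oxygen on the right carbons from the outset and needs no C–C bond formation on the seven-membered ring after the key step. That is what it offers in place of chiral-pool control at C8.

Key step: step 6

## Remarks on the chemistry (assumptions)

- The sense of induction of the bis(oxazoline) ligand is taken by analogy with simpler aryl diazoketones. If the 5R enantiomer of 12 prevails, the mirror-image ligand is used.
- The C4 configuration of 13–21 is drawn as expected for attack of the methyl nucleophile anti to C6 (hydroxyl trans to H5). This centre disappears in step 13.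
- The descriptor at C5 changes from S (12–21) to R (22, 23) only because C4 loses its oxygen and drops below C1 in priority. The spatial arrangement is unchanged.

## Route

Step 1
Reactants: 1 thymol
Product: 2 thymol methyl ether (1-isopropyl-2-methoxy-4-methylbenzene)
Conditions: MeI, K2CO3, acetone, reflux
Reagents that add atoms: iodomethane, CI
Why: Williamson ether synthesis on the phenoxide; the methyl ether later becomes the C8 enol ether and is inert until step 8.

Step 2
Reactants: 2 thymol methyl ether
Product: 4 5-isopropyl-4-methoxy-2-methylbenzaldehyde, via chloro ether 3 (not isolated)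
Conditions: Cl2CHOMe, TiCl4, CH2Cl2, -10 to 0 °C; then H2O
Reagents that add atoms: dichloromethyl methyl ether, COC(Cl)Cl; water, O
Why: Rieche formylation, a Friedel–Crafts alkylation by the TiCl4-activated dichloromethyl ether followed by hydrolysis of 3 on work-up; the methoxy group directs para, and the free ortho position is wedged between methoxy and methyl, so the formyl carbon (C2) enters at the future C1.

Step 3
Reactants: 4 5-isopropyl-4-methoxy-2-methylbenzaldehyde; 5 malonic acid
Product: 7 (E)-3-(5-isopropyl-4-methoxy-2-methylphenyl)acrylic acid, via benzylidenemalonic acid 6 (not isolated)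
Conditions: pyridine, piperidine (cat.), 100 °C
Reagents that add atoms: none
Why: Knoevenagel condensation with decarboxylation in hot pyridine (Doebner modification) adds C3 and C4 and gives the E acid.

Step 4
Reactants: 7 (E)-3-(5-isopropyl-4-methoxy-2-methylphenyl)acrylic acid
Product: 8 3-(5-isopropyl-4-methoxy-2-methylphenyl)propanoic acid
Conditions: H2 (1 atm), 10% Pd/C, EtOAc, rt
Reagents that add atoms: none
Why: Heterogeneous hydrogenation of the conjugated alkene; the arene and the aryl ether are not touched under these conditions.

Step 5
Reactants: 8 3-(5-isopropyl-4-methoxy-2-methylphenyl)propanoic acid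
Product: 10 1-diazo-4-(5-isopropyl-4-methoxy-2-methylphenyl)butan-2-one, via acid chloride 9 (not isolated)
Conditions: (COCl)2, DMF (cat.), CH2Cl2, 0 °C to rt; evaporate; Me3SiCHN2 (2.2 equiv), MeCN/THF, 0 °C to rt
Reagents that add atoms: oxalyl chloride, ClC(=O)C(=O)Cl (chlorine of 9 only); (trimethylsilyl)diazomethane, C[Si](C)(C)C=[N+]=[N-]
Why: Acid chloride formation followed by acylation of the silyl diazomethane (Arndt–Eistert-type diazoketone synthesis) installs C5 as the diazo carbon; no Lewis acid is present, so 9 does not cyclise onto the arene.

Step 6
Reactants: 10 1-diazo-4-(5-isopropyl-4-methoxy-2-methylphenyl)butan-2-one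
Product: 12 (5S)-8-methoxy-15-norguaia-1(10),6,8-trien-4-one [(8aS)-7-isopropyl-6-methoxy-4-methyl-3,8a-dihydroazulen-1(2H)-one], via norcaradiene 11 (not isolated)
Conditions: Cu(MeCN)4PF6 (5 mol %), 2,2'-(propane-2,2-diyl)bis[(4R)-4-phenyl-4,5-dihydrooxazole] (6 mol %), NaB[3,5-(CF3)2C6H3]4 (6 mol %), CH2Cl2, 40 °C, slow addition of 10
Reagents that add atoms: none
Why: The chiral copper complex (monovalent copper) expels dinitrogen from 10 and gives an electrophilic copper carbene at C5. C5 attacks the ipso carbon C1, which is para to methoxy and so the most nucleophilic ring carbon, in a 5-exo mode that closes the five-membered ring, and its second bond to C6 completes the cyclopropane of 11 (3-exo, a formal [2+1] addition to the arene C1–C6 bond). Norcaradiene 11 then opens by thermally allowed disrotatory 6π electrocyclic cleavage of C1–C6, so the seven-membered ring arises by one-carbon ring expansion of the benzene ring, with C5 between C1 and C6 and double bonds at C1=C10, C8=C9 and C6=C7. The closest known reaction type is the enantioselective intramolecular Buchner reaction of 1-diazo-4-arylbutan-2-ones to 3,8a-dihydroazulen-1(2H)-ones with copper bis(oxazoline) catalysts. C5 is the only new stereocenter; it is fixed when the ligand selects one enantiotopic face of the C1–C6 bond, and the ring opening breaks no bond to C5. The site selectivity needed is addition on the C6 side, which the methyl group on the other ortho carbon secures by hindrance, so that this carbon becomes C10 of the tetrasubstituted alkene. The chemoselectivity needed is cyclopropanation over aromatic substitution to a 2-tetralone; the absence of acid and of a Lewis-acidic metal favours it, and the methyl ether cannot be shed to a spirodienone. Product 12 is used at once, because H5 is alpha to the ketone and doubly allylic.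

Step 7
Reactants: 12 (5S)-8-methoxy-15-norguaia-1(10),6,8-trien-4-one
Product: 13 (4R,5S)-8-methoxyguaia-1(10),6,8-trien-4-ol
Conditions: MeLi, CeCl3, THF, -78 °C; then 12, -78 °C; aq NH4Cl
Reagents that add atoms: methylcerium dichloride (from MeLi and CeCl3), C[Ce](Cl)Cl
Why: Organocerium 1,2-addition; the reagent is nucleophilic but hardly basic, so the C4 ketone is methylated without enolisation toward C5. Attack anti to C6 puts methyl cis and hydroxyl trans to H5, a transient centre that matters only for the syn elimination of step 13.

Step 8
Reactants: 13 (4R,5S)-8-methoxyguaia-1(10),6,8-trien-4-ol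
Product: 14 (4R,5S)-4-hydroxyguaia-1(10),6-dien-8-one
Conditions: (CO2H)2·2H2O, THF/H2O, 0 °C
Reagents that add atoms: water, O
Why: Mild enol ether hydrolysis; kinetic protonation of the dienol ether at the alpha carbon C9, then loss of methanol from the hemiketal, gives the C8 ketone conjugated with C6=C7 and leaves C1=C10 in place, as with the dienol ethers of Birch reductions. The weak acid at 0 °C avoids ionisation of the tertiary alcohol and enolisation toward C9.

Step 9
Reactants: 14 (4R,5S)-4-hydroxyguaia-1(10),6-dien-8-one
Product: 15 (4R,5S,8S)-guaia-1(10),6-diene-4,8-diol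
Conditions: (R)-2-methyl-CBS-oxazaborolidine [(R)-1-methyl-3,3-diphenyltetrahydro-1H,3H-pyrrolo[1,2-c][1,3,2]oxazaborole] (0.3 equiv), catecholborane (3 equiv), toluene, -78 °C; then MeOH
Reagents that add atoms: none
Why: Corey–Bakshi–Shibata reduction; the alpha-branched alkenyl carbon C7 acts as the large group and the C9 methylene as the small one, so the R catalyst delivers hydride to the face that gives 8S irrespective of the remote C5. Catecholborane reduces the enone 1,2 and does not hydroborate the alkenes.

Step 10
Reactants: 15 (4R,5S,8S)-guaia-1(10),6-diene-4,8-diol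
Product: 16 (4R,5S,7R,8S)-guai-1(10)-ene-4,8-diol
Conditions: [Ir(cod)(PCy3)(py)]PF6 (5 mol %), H2 (1 atm), CH2Cl2, 0 °C
Reagents that add atoms: none
Why: Hydroxyl-directed homogeneous hydrogenation; the cationic iridium catalyst binds the C8 hydroxyl and adds hydrogen to C6=C7 from that face, so H7 is cis and the isopropyl group trans to oxygen (7R). The C4 hydroxyl lies on the same face and reinforces this, and the tetrasubstituted C1=C10 bond reacts much more slowly.

Step 11
Reactants: 17 vanillic acid
Product: 19 4-(tert-butyldimethylsilyloxy)-3-methoxybenzoic acid, via bis-silyl vanillate 18 (not isolated)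
Conditions: TBSCl (2.5 equiv), imidazole, DMF, rt; then AcOH/THF/H2O, rt
Reagents that add atoms: tert-butyldimethylsilyl chloride, CC(C)(C)[Si](C)(C)Cl
Why: Silylation of both hydroxyl groups followed by selective hydrolysis of the labile silyl ester; the aryl silyl ether is stable to aqueous acetic acid.

Step 12
Reactants: 16 (4R,5S,7R,8S)-guai-1(10)-ene-4,8-diol; 19 4-(tert-butyldimethylsilyloxy)-3-methoxybenzoic acid
Product: 20 (4R,5S,7R,8S)-4-hydroxyguai-1(10)-en-8-yl 4-(tert-butyldimethylsilyloxy)-3-methoxybenzoate
Conditions: DCC, 4-(dimethylamino)pyridine, CH2Cl2, 0 °C to rt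
Reagents that add atoms: none
Why: Steglich esterification; only the secondary C8 hydroxyl is acylated, the tertiary C4 hydroxyl is inert under these conditions, and C8 keeps its configuration because the C–O bond is not broken.

Step 13
Reactants: 20 (4R,5S,7R,8S)-4-hydroxyguai-1(10)-en-8-yl 4-(tert-butyldimethylsilyloxy)-3-methoxybenzoate
Product: 22 (5R,7R,8S)-guaia-1(10),3-dien-8-yl 4-(tert-butyldimethylsilyloxy)-3-methoxybenzoate, via sulfamate salt 21 (not isolated)
Conditions: MeO2CN(-)SO2N(+)Et3 (Burgess reagent), benzene, 50 °C
Reagents that add atoms: Burgess reagent, CC[N+](CC)(CC)S(=O)(=O)[N-]C(=O)OC (atoms kept in 21 only)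
Why: Burgess dehydration; sulfamate 21 eliminates by a syn (Ei-type) pathway, H5 is trans to the leaving group and cannot be taken, and of the remaining syn hydrogens the ring hydrogen at C3 gives the more substituted endocyclic C3=C4 alkene. The neutral conditions spare the ester, the silyl ether and the new skipped diene.

Step 14
Reactants: 22 (5R,7R,8S)-guaia-1(10),3-dien-8-yl 4-(tert-butyldimethylsilyloxy)-3-methoxybenzoate
Product: 23 (5R,7R,8S)-guaia-1(10),3-dien-8-yl 4-hydroxy-3-methoxybenzoate (CNP0156298.2)
Conditions: Bu4NF, AcOH, THF, 0 °C
Reagents that add atoms: none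
Why: Fluoride cleavage of the aryl silyl ether, buffered with acetic acid so that the phenoxide is protonated at once and neither the ester nor the doubly allylic C2 and C5 positions meet base.

## Compound list

1 | thymol (2-isopropyl-5-methylphenol) | Cc1ccc(C(C)C)c(O)c1 | starting material
2 | thymol methyl ether (1-isopropyl-2-methoxy-4-methylbenzene) | COc1cc(C)ccc1C(C)C | intermediate
3 | 1-[chloro(methoxy)methyl]-5-isopropyl-4-methoxy-2-methylbenzene (racemic at the chloro ether carbon) | COC(Cl)c1cc(C(C)C)c(OC)cc1C | intermediate (not isolated)
4 | 5-isopropyl-4-methoxy-2-methylbenzaldehyde | O=Cc1cc(C(C)C)c(OC)cc1C | intermediate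
5 | malonic acid | OC(=O)CC(=O)O | starting material
6 | 2-(5-isopropyl-4-methoxy-2-methylbenzylidene)malonic acid | OC(=O)C(=Cc1cc(C(C)C)c(OC)cc1C)C(=O)O | intermediate (not isolated)
7 | (E)-3-(5-isopropyl-4-methoxy-2-methylphenyl)acrylic acid | OC(=O)/C=C/c1cc(C(C)C)c(OC)cc1C | intermediate
8 | 3-(5-isopropyl-4-methoxy-2-methylphenyl)propanoic acid | OC(=O)CCc1cc(C(C)C)c(OC)cc1C | intermediate
9 | 3-(5-isopropyl-4-methoxy-2-methylphenyl)propanoyl chloride | ClC(=O)CCc1cc(C(C)C)c(OC)cc1C | intermediate (not isolated)
10 | 1-diazo-4-(5-isopropyl-4-methoxy-2-methylphenyl)butan-2-one | [N-]=[N+]=CC(=O)CCc1cc(C(C)C)c(OC)cc1C | intermediate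
11 | norcaradiene valence isomer of 12 (cyclopropane C1–C5–C6, cis-fused, same C5 configuration as 12) | O=C1CC[C@]23C(C)=CC(OC)=C(C(C)C)[C@H]2[C@H]13 | intermediate (not isolated)
12 | (5S)-8-methoxy-15-norguaia-1(10),6,8-trien-4-one [(8aS)-7-isopropyl-6-methoxy-4-methyl-3,8a-dihydroazulen-1(2H)-one] | O=C1CCC2=C(C)C=C(OC)C(C(C)C)=C[C@H]12 | intermediate
13 | (4R,5S)-8-methoxyguaia-1(10),6,8-trien-4-ol | COC1=CC(C)=C2CC[C@@](C)(O)[C@H]2C=C1C(C)C | intermediate
14 | (4R,5S)-4-hydroxyguaia-1(10),6-dien-8-one | O=C1CC(C)=C2CC[C@@](C)(O)[C@H]2C=C1C(C)C | intermediate
15 | (4R,5S,8S)-guaia-1(10),6-diene-4,8-diol | O[C@H]1CC(C)=C2CC[C@@](C)(O)[C@H]2C=C1C(C)C | intermediate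
16 | (4R,5S,7R,8S)-guai-1(10)-ene-4,8-diol | O[C@H]1CC(C)=C2CC[C@@](C)(O)[C@H]2C[C@@H]1C(C)C | intermediate
17 | vanillic acid (4-hydroxy-3-methoxybenzoic acid) | COc1cc(C(=O)O)ccc1O | starting material
18 | tert-butyldimethylsilyl 4-(tert-butyldimethylsilyloxy)-3-methoxybenzoate | COc1cc(C(=O)O[Si](C)(C)C(C)(C)C)ccc1O[Si](C)(C)C(C)(C)C | intermediate (not isolated)
19 | 4-(tert-butyldimethylsilyloxy)-3-methoxybenzoic acid | COc1cc(C(=O)O)ccc1O[Si](C)(C)C(C)(C)C | intermediate
20 | (4R,5S,7R,8S)-4-hydroxyguai-1(10)-en-8-yl 4-(tert-butyldimethylsilyloxy)-3-methoxybenzoate | COc1cc(C(=O)O[C@H]2CC(C)=C3CC[C@@](C)(O)[C@H]3C[C@@H]2C(C)C)ccc1O[Si](C)(C)C(C)(C)C | intermediate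
21 | triethylammonium salt of the C4 N-(methoxycarbonyl)sulfamate of 20 | COc1cc(C(=O)O[C@H]2CC(C)=C3CC[C@@](C)(OS(=O)(=O)[N-]C(=O)OC)[C@H]3C[C@@H]2C(C)C)ccc1O[Si](C)(C)C(C)(C)C.CC[NH+](CC)CC | intermediate (not isolated)
22 | (5R,7R,8S)-guaia-1(10),3-dien-8-yl 4-(tert-butyldimethylsilyloxy)-3-methoxybenzoate | COc1cc(C(=O)O[C@H]2CC(C)=C3CC=C(C)[C@H]3C[C@@H]2C(C)C)ccc1O[Si](C)(C)C(C)(C)C | intermediate
23 | (5R,7R,8S)-guaia-1(10),3-dien-8-yl 4-hydroxy-3-methoxybenzoate (CNP0156298.2) | COc1cc(C(=O)O[C@H]2CC(C)=C3CC=C(C)[C@H]3C[C@@H]2C(C)C)ccc1O | target

## Step count and least certain steps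

Total: 14 steps. Longest linear sequence: 13 steps (steps 1–10 and 12–14 from thymol 1); step 11 is a one-step branch from vanillic acid 17. C5 is set in step 6, C8 in step 9 and C7 in step 10; the transient C4 centre is made in step 7 and removed in step 13.

**Step 6 (key step).** The most likely failure is a stepwise course. Attack at the ipso carbon gives a spiro arenium ion stabilised by the para methoxy group; this can lose the memory of the catalyst's face selection and can rearrange by a 1,2-shift to a 2-tetralone instead of closing to 11. A tetrasubstituted, electron-rich arene is also outside the substrates for which the ligand is known to perform well.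
Fallback: enantiocontrol is moved away from the ring expansion. From 10, the achiral catalyst Rh2(OAc)4 (divalent rhodium) in CH2Cl2 gives racemic material. That is 12 together with the enantiomeric azulenone F2, formed through 11 and the enantiomeric norcaradiene F1. The racemate is taken through steps 7 and 8 unchanged, giving 13 with the enantiomeric alcohol F3 and then 14 with the enantiomeric dienone F4. Step 9 then serves as the resolving step: the reagent-controlled reduction gives 15 and the diastereomeric diol F5, which are separated by chromatography. The route is rejoined at 15.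

**Step 13.** The most likely failure is poor regioselectivity of the elimination: loss of a methyl hydrogen to the exocyclic C4=C15 alkene, or partial ionisation to a C4 cation that loses H5 to give the conjugated C4=C5 diene. A tertiary sulfamate has considerable ion-pair character, and only the syn geometry argues against these paths.
Fallback: the C4 methyl group and the C3=C4 bond are introduced together by cross-coupling, so no elimination is needed; this also bypasses step 7. From 12, NaBH4/CeCl3·7H2O (MeOH, -78 °C) gives the C4 alcohol F6, which is silylated (TBSCl, imidazole, DMF) to the silyl ether F7. Hydrolysis as in step 8 gives the dienone F8. Reduction as in step 9 gives the allylic alcohol F9. Hydrogenation as in step 10 gives the alcohol F10. Esterification with 19 as in step 12 gives the ester F11. Camphorsulfonic acid in MeOH removes the alkyl silyl ether, which is more acid-labile than the aryl silyl ether, to give the hydroxy ester F12. Dess–Martin periodinane oxidises this to the ketone F13. Kinetic deprotonation at the C3 methylene (KN(SiMe3)2, THF, -78 °C) and trapping with PhNTf2 gives the enol triflate F14. Negishi coupling (MeZnCl, Pd(PPh3)4, THF, rt) returns to the route at 22.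

**Step 10.** The most likely failure is loss of chemoselectivity: slow hydrogenation or migration of the tetrasubstituted C1=C10 bond, which is homoallylic to both hydroxyl groups and can be reached by the same coordinated iridium hydride.
Fallback: the conjugated double bond is reduced by a reagent that cannot touch an isolated alkene, at the price of control at C7. From 14, [(Ph3P)CuH]6 (monovalent copper) in benzene reduces only the enone C6=C7 bond and gives the saturated ketone F15 together with the 7-epimeric ketone F16. Reduction of the mixture as in step 9 gives 16 from F15 and the 7-epimeric diol F17 from F16. Diol 16 is separated by chromatography, and the route is rejoined at 16.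

**Step 9.** The most likely failure is weak reagent control. The two flanks of the C8 ketone (an isopropyl-bearing alkenyl carbon and an allylic methylene) may not be distinguished as clearly as in simple enones, and the free C4 hydroxyl consumes borane and may perturb the catalyst.
Fallback: reduction without catalyst control, with separation and recycling. From 14, NaBH4/CeCl3·7H2O (MeOH, -78 °C) gives 15 together with the 8-epimeric diol F18. The two diastereomers are separated, and F18 is returned to 14 by oxidation of its allylic hydroxyl with MnO2 (CH2Cl2). The route is rejoined at 15.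

## Further compounds

F1 | step 6 | enantiomer of norcaradiene 11 (not isolated) | O=C1CC[C@@]23C(C)=CC(OC)=C(C(C)C)[C@@H]2[C@@H]13
F2 | step 6 | (5R)-8-methoxy-15-norguaia-1(10),6,8-trien-4-one (enantiomer of 12) | O=C1CCC2=C(C)C=C(OC)C(C(C)C)=C[C@@H]12
F3 | step 6 | (4S,5R)-8-methoxyguaia-1(10),6,8-trien-4-ol (enantiomer of 13) | COC1=CC(C)=C2CC[C@](C)(O)[C@@H]2C=C1C(C)C
F4 | step 6 | (4S,5R)-4-hydroxyguaia-1(10),6-dien-8-one (enantiomer of 14) | O=C1CC(C)=C2CC[C@](C)(O)[C@@H]2C=C1C(C)C
F5 | step 6 | (4S,5R,8S)-guaia-1(10),6-diene-4,8-diol | O[C@H]1CC(C)=C2CC[C@](C)(O)[C@@H]2C=C1C(C)C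
F6 | step 13 | (4R,5S)-8-methoxy-15-norguaia-1(10),6,8-trien-4-ol | COC1=CC(C)=C2CC[C@@H](O)[C@H]2C=C1C(C)C
F7 | step 13 | (4R,5S)-4-(tert-butyldimethylsilyloxy)-8-methoxy-15-norguaia-1(10),6,8-triene | COC1=CC(C)=C2CC[C@@H](O[Si](C)(C)C(C)(C)C)[C@H]2C=C1C(C)C
F8 | step 13 | (4R,5S)-4-(tert-butyldimethylsilyloxy)-15-norguaia-1(10),6-dien-8-one | O=C1CC(C)=C2CC[C@@H](O[Si](C)(C)C(C)(C)C)[C@H]2C=C1C(C)C
F9 | step 13 | (4R,5S,8S)-4-(tert-butyldimethylsilyloxy)-15-norguaia-1(10),6-dien-8-ol | O[C@H]1CC(C)=C2CC[C@@H](O[Si](C)(C)C(C)(C)C)[C@H]2C=C1C(C)C
F10 | step 13 | (4R,5S,7R,8S)-4-(tert-butyldimethylsilyloxy)-15-norguai-1(10)-en-8-ol | O[C@H]1CC(C)=C2CC[C@@H](O[Si](C)(C)C(C)(C)C)[C@H]2C[C@@H]1C(C)C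
F11 | step 13 | (4R,5S,7R,8S)-4-(tert-butyldimethylsilyloxy)-15-norguai-1(10)-en-8-yl 4-(tert-butyldimethylsilyloxy)-3-methoxybenzoate | COc1cc(C(=O)O[C@H]2CC(C)=C3CC[C@@H](O[Si](C)(C)C(C)(C)C)[C@H]3C[C@@H]2C(C)C)ccc1O[Si](C)(C)C(C)(C)C
F12 | step 13 | (4R,5S,7R,8S)-4-hydroxy-15-norguai-1(10)-en-8-yl 4-(tert-butyldimethylsilyloxy)-3-methoxybenzoate | COc1cc(C(=O)O[C@H]2CC(C)=C3CC[C@@H](O)[C@H]3C[C@@H]2C(C)C)ccc1O[Si](C)(C)C(C)(C)C
F13 | step 13 | (5S,7R,8S)-4-oxo-15-norguai-1(10)-en-8-yl 4-(tert-butyldimethylsilyloxy)-3-methoxybenzoate | COc1cc(C(=O)O[C@H]2CC(C)=C3CCC(=O)[C@H]3C[C@@H]2C(C)C)ccc1O[Si](C)(C)C(C)(C)C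
F14 | step 13 | (5S,7R,8S)-4-(trifluoromethylsulfonyloxy)-15-norguaia-1(10),3-dien-8-yl 4-(tert-butyldimethylsilyloxy)-3-methoxybenzoate | COc1cc(C(=O)O[C@H]2CC(C)=C3CC=C(OS(=O)(=O)C(F)(F)F)[C@H]3C[C@@H]2C(C)C)ccc1O[Si](C)(C)C(C)(C)C
F15 | step 10 | (4R,5S,7R)-4-hydroxyguai-1(10)-en-8-one | O=C1CC(C)=C2CC[C@@](C)(O)[C@H]2C[C@@H]1C(C)C
F16 | step 10 | (4R,5S,7S)-4-hydroxyguai-1(10)-en-8-one | O=C1CC(C)=C2CC[C@@](C)(O)[C@H]2C[C@H]1C(C)C
F17 | step 10 | (4R,5S,7S,8S)-guai-1(10)-ene-4,8-diol | O[C@H]1CC(C)=C2CC[C@@](C)(O)[C@H]2C[C@H]1C(C)C
F18 | step 9 | (4R,5S,8R)-guaia-1(10),6-diene-4,8-diol | O[C@@H]1CC(C)=C2CC[C@@](C)(O)[C@H]2C=C1C(C)C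
A1 | alternative 1 | bromo aldehyde: cyclopentene with C3=C4 and C5, a C10 dioxolane–CH2–CHO arm on C1 and an (E)-4-bromo-3-methylbut-2-enyl arm on C5 | O=CCC1(OCCO1)[C@@H]2CC=C(C)[C@H]2C/C=C(\C)CBr
A2 | alternative 1 | trans-fused hydroazulenol with C10 dioxolane, C8 hydroxyl, C7 isopropenyl and C3=C4 | O[C@H]1CC2(OCCO2)[C@@H]3CC=C(C)[C@H]3C[C@@H]1C(C)=C
A3 | alternative 2 | allenyne with C7 isopropyl, C8 silyloxy, methyl alkyne (C4, C5) and 1,1-disubstituted allene (C10, C1, C2) | CC#CC[C@H](C(C)C)[C@@H](O[Si](C)(C)C(C)(C)C)CC(C)=C=C
A4 | alternative 2 | hydroazulene dienone with C3 ketone, C4=C5, C1=C10, C7 isopropyl and C8 silyloxy | O=C1CC2=C(C)C[C@H](O[Si](C)(C)C(C)(C)C)[C@@H](C(C)C)CC2=C1C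
A5 | alternative 3 | lactone with C7 carbonyl, C8 silyloxy and quaternary C10 bearing methyl and the ketal-protected cyclopentenyl group | O=C1O[C@@](C)(C2=CC3(OCCO3)CC2)C[C@@H]1O[Si](C)(C)C(C)(C)C
A6 | alternative 3 | 2-methylenetetrahydrofuran derived from A5 (exocyclic methylene carbon is C6) | C=C1O[C@@](C)(C2=CC3(OCCO3)CC2)C[C@@H]1O[Si](C)(C)C(C)(C)C
A7 | alternative 3 | hydroazulenone with C7 ketone, C1=C10, C5–H, C4 dioxolane and C8 silyloxy | O=C1C[C@H]2C(CCC23OCCO3)=C(C)C[C@@H]1O[Si](C)(C)C(C)(C)C
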